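The plan rests on cutting C5–C6 together with the lactone C12–O bond. C6 is an allylic carbinol carbon lying between the Z-alkenyl carbon C5 and C7, and C7 carries the acrylate unit C11(=C13)–C12. One alkenylchromium addition to a C6 aldehyde should therefore close the ten-membered carbocycle (C1–C10), set C6, and let the C6 alkoxide close the α-methylene-γ-lactone (O, C6, C7, C11, C12) on the C12 methyl ester. The precursor is an open-chain aldehyde bearing the (Z)-C5 iodide, the acrylate, the C9 acetate, the C14 (R)-2-methylbutanoate and a C8 silyl ether; it is joined from two fragments at C9–C10, with C5 masked as a vinylsilane until then.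

Key step: step 18

Remarks on the chemistry:
- Locants follow germacrane numbering (ring C1–C10, C11=C13 methylene, C12 carbonyl, C14 on C10, C15 on C4).
- 2-[(4-Methoxybenzyl)oxy]acetaldehyde is assumed to be a purchasable building block.
- The CIP label at C7 changes with the groups on C6 and C8 although the spatial arrangement stays the same throughout.

Step 1
Reactants: 1 (4-bromobut-1-yn-1-yl)trimethylsilane; 2 propyne
Product: 6 [(5Z)-6-iodo-5-methylhex-5-en-1-yn-1-yl]trimethylsilane, via Grignard reagent 3 (not isolated), via alkylcopper 4 (not isolated), via alkenylcopper 5 (not isolated)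
Conditions: Mg, Et2O; CuBr·SMe2, Et2O/Me2S, −45 °C; 2, −25 °C; I2, −50 to 0 °C
Reagents that add atoms: iodine, [I][I]
Why: Carbocupration of a terminal alkyne: the alkylcopper adds syn across propyne with the alkyl group on the substituted carbon, and iodinolysis of the alkenylcopper with retention places iodine cis to the chain, which is the Z geometry of C4=C5.

Step 2
Reactants: 6 [(5Z)-6-iodo-5-methylhex-5-en-1-yn-1-yl]trimethylsilane
Product: 8 [(1Z)-2-methylhex-1-en-5-yne-1,6-diyl]bis(trimethylsilane), via alkenyllithium 7 (not isolated)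
Conditions: t-BuLi (2.1 equiv), Et2O, −78 °C; TMSCl, −78 °C to rt
Reagents that add atoms: chlorotrimethylsilane, C[Si](C)(C)Cl
Why: Iodine–lithium exchange and silylation both proceed with retention at the alkenyl carbon, so C5 becomes a vinylsilane that is inert to the tin, iodine and chromium chemistry needed at C10 and can be returned to the iodide later.

Step 3
Reactants: 8 [(1Z)-2-methylhex-1-en-5-yne-1,6-diyl]bis(trimethylsilane)
Product: 10 (6Z)-6-methyl-7-(trimethylsilyl)hept-6-en-2-yn-1-ol, via lithium acetylide 9 (not isolated)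
Conditions: MeLi·LiBr, THF, 0 °C to rt; (CH2O)n, 0 °C to rt; H2O
Reagents that add atoms: paraformaldehyde (as formaldehyde), C=O
Why: Methyllithium cleaves the alkynyl C–Si bond but not the alkenyl C–Si bond, and the acetylide is hydroxymethylated in a standard acetylide addition to formaldehyde that brings in C14.

Step 4
Reactants: 10 (6Z)-6-methyl-7-(trimethylsilyl)hept-6-en-2-yn-1-ol
Product: 11 (2Z,6Z)-6-methyl-2-(tributylstannyl)-7-(trimethylsilyl)hepta-2,6-dien-1-ol
Conditions: Bu3SnH, [Cp*RuCl]4 (cat.), CH2Cl2, rt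
Reagents that add atoms: tributyltin hydride, CCCC[SnH](CCCC)CCCC
Why: Hydroxyl-directed ruthenium-catalysed trans-hydrostannation of a propargylic alcohol puts tin on the carbon next to the carbinol (C10) and hydrogen trans to it on C1, which fixes C2 cis to the future C9 as the Z olefin C1=C10 requires.

Step 5
Reactants: 11 (2Z,6Z)-6-methyl-2-(tributylstannyl)-7-(trimethylsilyl)hepta-2,6-dien-1-ol
Product: 12 (2Z,6Z)-2-iodo-6-methyl-7-(trimethylsilyl)hepta-2,6-dien-1-ol
Conditions: I2 (1.05 equiv), CH2Cl2, 0 °C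
Reagents that add atoms: iodine, [I][I]
Why: Iododestannylation proceeds with retention and is far faster than attack of iodine on the vinylsilane, so only C10 becomes an alkenyl iodide.

Step 6
Reactants: 13 2-[(4-methoxybenzyl)oxy]acetaldehyde; 14 methyl acrylate
Product: 15 methyl 3-hydroxy-4-[(4-methoxybenzyl)oxy]-2-methylidenebutanoate (racemic)
Conditions: DABCO, 14 (excess), rt
Reagents that add atoms: none
Why: Morita–Baylis–Hillman reaction of an activated α-alkoxy aldehyde with an acrylate; the carbinol centre disappears in the next step, so no stereocontrol is needed.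

Step 7
Reactants: 15 methyl 3-hydroxy-4-[(4-methoxybenzyl)oxy]-2-methylidenebutanoate
Product: 16 methyl (2Z)-2-(bromomethyl)-4-[(4-methoxybenzyl)oxy]but-2-enoate
Conditions: NBS, Me2S, CH2Cl2, 0 °C to rt
Reagents that add atoms: N-bromosuccinimide, O=C1CCC(=O)N1Br
Why: The bromosulfonium salt activates the allylic alcohol and bromide enters with allylic transposition (SN2'), the usual route from Morita–Baylis–Hillman alcohols to (Z)-2-(bromomethyl)alk-2-enoates.

Step 8
Reactants: 16 methyl (2Z)-2-(bromomethyl)-4-[(4-methoxybenzyl)oxy]but-2-enoate; 17 (4R)-2,2-dimethyl-1,3-dioxolane-4-carbaldehyde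
Product: 19 methyl (3S,4S)-4-[(4R)-2,2-dimethyl-1,3-dioxolan-4-yl]-4-hydroxy-3-{[(4-methoxybenzyl)oxy]methyl}-2-methylidenebutanoate, via allylindium bromide 18 (not isolated)
Conditions: In powder, THF/H2O (1:1), rt
Reagents that add atoms: none
Why: Barbier-type indium allylation: the allylindium adds through its γ-carbon in a chair transition state that should give the syn relation between the new hydroxyl (C8) and the CH2OPMB branch (C7), and Felkin–Anh attack anti to the dioxolane oxygen should set C8 against the acetonide centre, which is itself erased in step 11.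

Step 9
Reactants: 19 methyl (3S,4S)-4-[(4R)-2,2-dimethyl-1,3-dioxolan-4-yl]-4-hydroxy-3-{[(4-methoxybenzyl)oxy]methyl}-2-methylidenebutanoate
Product: 20 methyl (3S,4S)-4-[(tert-butyldimethylsilyl)oxy]-4-[(4R)-2,2-dimethyl-1,3-dioxolan-4-yl]-3-{[(4-methoxybenzyl)oxy]methyl}-2-methylidenebutanoate
Conditions: TBSOTf, 2,6-lutidine, CH2Cl2, −78 to 0 °C
Reagents that add atoms: tert-butyldimethylsilyl trifluoromethanesulfonate, CC(C)(C)[Si](C)(C)OS(=O)(=O)C(F)(F)F
Why: Silylation of a hindered secondary alcohol with the silyl triflate, which also stops the C8 hydroxyl from lactonising on the C12 ester.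

Step 10
Reactants: 20 methyl (3S,4S)-4-[(tert-butyldimethylsilyl)oxy]-4-[(4R)-2,2-dimethyl-1,3-dioxolan-4-yl]-3-{[(4-methoxybenzyl)oxy]methyl}-2-methylidenebutanoate
Product: 21 methyl (3S,4S,5R)-4-[(tert-butyldimethylsilyl)oxy]-5,6-dihydroxy-3-{[(4-methoxybenzyl)oxy]methyl}-2-methylidenehexanoate
Conditions: AcOH/H2O (4:1), rt
Reagents that add atoms: none
Why: Acid hydrolysis of a terminal isopropylidene acetal, under which the hindered secondary silyl ether and the PMB ether should survive.

Step 11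
Reactants: 21 methyl (3S,4S,5R)-4-[(tert-butyldimethylsilyl)oxy]-5,6-dihydroxy-3-{[(4-methoxybenzyl)oxy]methyl}-2-methylidenehexanoate
Product: 22 methyl (3S,4S)-4-[(tert-butyldimethylsilyl)oxy]-3-{[(4-methoxybenzyl)oxy]methyl}-2-methylidene-5-oxopentanoate
Conditions: NaIO4, THF/H2O, 0 °C to rt
Reagents that add atoms: none
Why: Periodate glycol cleavage gives the C9 aldehyde under neutral conditions that should leave the α-silyloxy centre C8 untouched; the aldehyde is used without chromatography.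

Step 12
Reactants: 12 (2Z,6Z)-2-iodo-6-methyl-7-(trimethylsilyl)hepta-2,6-dien-1-ol; 22 methyl (3S,4S)-4-[(tert-butyldimethylsilyl)oxy]-3-{[(4-methoxybenzyl)oxy]methyl}-2-methylidene-5-oxopentanoate
Product: 24 methyl (3S,4S,5R,6Z,10Z)-4-[(tert-butyldimethylsilyl)oxy]-5-hydroxy-6-(hydroxymethyl)-3-{[(4-methoxybenzyl)oxy]methyl}-10-methyl-2-methylidene-11-(trimethylsilyl)undeca-6,10-dienoate, via alkenylchromium 23 (not isolated)
Conditions: 12 (1.5 equiv), CrCl2 (6 equiv), NiCl2 (cat.), DMSO, rt; aq. NH4Cl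
Reagents that add atoms: none
Why: Nozaki–Hiyama–Kishi coupling of the two fragments: the C10 alkenylchromium, formed with retention, should add to the α-silyloxy aldehyde in the Felkin–Anh sense (anti to the C8–O bond) to give the 8,9-anti carbinol and so set C9, while the C5 vinylsilane is inert to nickel and chromium and the free C14 hydroxyl avoids a β-acyloxy alkenylmetal that could eliminate.

Step 13
Reactants: 24 methyl (3S,4S,5R,6Z,10Z)-4-[(tert-butyldimethylsilyl)oxy]-5-hydroxy-6-(hydroxymethyl)-3-{[(4-methoxybenzyl)oxy]methyl}-10-methyl-2-methylidene-11-(trimethylsilyl)undeca-6,10-dienoate; 25 (2R)-2-methylbutanoic acid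
Product: 26 methyl (3S,4S,5R,6Z,10Z)-4-[(tert-butyldimethylsilyl)oxy]-5-hydroxy-3-{[(4-methoxybenzyl)oxy]methyl}-10-methyl-6-({[(2R)-2-methylbutanoyl]oxy}methyl)-2-methylidene-11-(trimethylsilyl)undeca-6,10-dienoate
Conditions: 25 (1.05 equiv), EDC·HCl, DMAP (cat.), CH2Cl2, 0 °C
Reagents that add atoms: none
Why: Steglich-type esterification in which the primary allylic C14 hydroxyl should react well before the hindered secondary C9 hydroxyl, and mild carbodiimide activation at 0 °C should leave the α-centre of the acid untouched.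

Step 14
Reactants: 26 methyl (3S,4S,5R,6Z,10Z)-4-[(tert-butyldimethylsilyl)oxy]-5-hydroxy-3-{[(4-methoxybenzyl)oxy]methyl}-10-methyl-6-({[(2R)-2-methylbutanoyl]oxy}methyl)-2-methylidene-11-(trimethylsilyl)undeca-6,10-dienoate
Product: 27 methyl (3S,4S,5R,6Z,10Z)-5-acetoxy-4-[(tert-butyldimethylsilyl)oxy]-3-{[(4-methoxybenzyl)oxy]methyl}-10-methyl-6-({[(2R)-2-methylbutanoyl]oxy}methyl)-2-methylidene-11-(trimethylsilyl)undeca-6,10-dienoate
Conditions: Ac2O, pyridine, DMAP (cat.), CH2Cl2, rt
Reagents that add atoms: acetic anhydride, CC(=O)OC(C)=O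
Why: DMAP-catalysed acetylation of the remaining secondary allylic alcohol; the C8 oxygen is already silylated, so no acyl migration can follow.

Step 15
Reactants: 27 methyl (3S,4S,5R,6Z,10Z)-5-acetoxy-4-[(tert-butyldimethylsilyl)oxy]-3-{[(4-methoxybenzyl)oxy]methyl}-10-methyl-6-({[(2R)-2-methylbutanoyl]oxy}methyl)-2-methylidene-11-(trimethylsilyl)undeca-6,10-dienoate
Product: 28 methyl (3S,4S,5R,6Z,10Z)-5-acetoxy-4-[(tert-butyldimethylsilyl)oxy]-11-iodo-3-{[(4-methoxybenzyl)oxy]methyl}-10-methyl-6-({[(2R)-2-methylbutanoyl]oxy}methyl)-2-methylideneundeca-6,10-dienoate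
Conditions: NIS, MeCN/ClCH2CN (4:1), 0 °C to rt, dark
Reagents that add atoms: N-iodosuccinimide, O=C1CCC(=O)N1I
Why: Iododesilylation of a vinylsilane: ipso attack of the iodonium ion gives a tertiary β-silyl cation that loses silicon with retention, so the geometry set in step 1 returns as the (Z)-C5 iodide, while the electron-poor acrylate and the C1=C10 olefin flanked by two acyloxy groups should not react and the PMB ring is not iodinated without acid.

Step 16
Reactants: 28 methyl (3S,4S,5R,6Z,10Z)-5-acetoxy-4-[(tert-butyldimethylsilyl)oxy]-11-iodo-3-{[(4-methoxybenzyl)oxy]methyl}-10-methyl-6-({[(2R)-2-methylbutanoyl]oxy}methyl)-2-methylideneundeca-6,10-dienoate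
Product: 29 methyl (3S,4S,5R,6Z,10Z)-5-acetoxy-4-[(tert-butyldimethylsilyl)oxy]-3-(hydroxymethyl)-11-iodo-10-methyl-6-({[(2R)-2-methylbutanoyl]oxy}methyl)-2-methylideneundeca-6,10-dienoate
Conditions: DDQ, CH2Cl2/pH 7 buffer, 0 °C
Reagents that add atoms: none
Why: Oxidative cleavage of the PMB ether by DDQ is neutral and leaves the silyl ether, the esters and the alkenyl iodide alone; the γ-hydroxy acrylate is oxidised at once so that it does not lactonise.

Step 17
Reactants: 29 methyl (3S,4S,5R,6Z,10Z)-5-acetoxy-4-[(tert-butyldimethylsilyl)oxy]-3-(hydroxymethyl)-11-iodo-10-methyl-6-({[(2R)-2-methylbutanoyl]oxy}methyl)-2-methylideneundeca-6,10-dienoate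
Product: 30 methyl (3R,4S,5R,6Z,10Z)-5-acetoxy-4-[(tert-butyldimethylsilyl)oxy]-3-formyl-11-iodo-10-methyl-6-({[(2R)-2-methylbutanoyl]oxy}methyl)-2-methylideneundeca-6,10-dienoate
Conditions: Dess–Martin periodinane, pyridine, CH2Cl2, 0 °C
Reagents that add atoms: none
Why: Dess–Martin oxidation under buffered, non-basic conditions should give the α-branched β,γ-unsaturated aldehyde without epimerisation at C7 or loss of the C8 silyloxy group; it is used directly.

Step 18
Reactants: 30 methyl (3R,4S,5R,6Z,10Z)-5-acetoxy-4-[(tert-butyldimethylsilyl)oxy]-3-formyl-11-iodo-10-methyl-6-({[(2R)-2-methylbutanoyl]oxy}methyl)-2-methylideneundeca-6,10-dienoate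
Product: 33 (6R,7S,8S,9R)-9-acetoxy-8-[(tert-butyldimethylsilyl)oxy]-14-{[(2R)-2-methylbutanoyl]oxy}germacra-1(10)Z,4Z,11(13)-trien-12,6-olide, via alkenylchromium 31 (not isolated), via chromium alkoxide 32 (not isolated)
Conditions: CrCl2 (10 equiv), NiCl2 (cat.), degassed DMSO/THF, 2 mM (slow addition of 30), rt; aq. NH4Cl
Reagents that add atoms: none
Why: CrCl2 reduces NiCl2 to zerovalent nickel, which inserts into the C5–I bond with retention of the Z geometry; transmetalation gives the alkenylchromium 31 (trivalent chromium), this adds to the C6 aldehyde, and the chromium alkoxide 32 then attacks the C12 methyl ester and expels methoxide. The closest known reaction type is the NiCl2/CrCl2-mediated Nozaki–Hiyama–Kishi macrocyclisation of an alkenyl iodide onto an aldehyde, followed here by lactonisation of a γ-alkoxy acrylate as in chromium-mediated syntheses of α-methylene-γ-lactones. The carbocycle (C1–C10) closes by 10-exo-trig carbonyl addition with C4=C5 endocyclic, and the lactone (O, C6, C7, C11, C12) by 5-exo-trig acyl substitution. The new centre C6 is controlled by C7: in the Felkin–Anh arrangement the alkenyl group arrives anti to the C7–C8 bond of the forming ring, so the C6 oxygen ends trans to the acrylate branch on the ten-membered ring, and this is the arrangement that closes to the less strained trans-fused lactone. The step needs addition to the aldehyde in preference to the acetate, the two esters and the acrylate, and ring closure in preference to chain growth; the first follows from the carbonyl selectivity and low basicity of organochromium reagents, the second from high dilution together with the two Z olefins and the C8/C9 substituents, which fold the chain and bring C5 close to C6.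

Step 19
Reactants: 33 (6R,7S,8S,9R)-9-acetoxy-8-[(tert-butyldimethylsilyl)oxy]-14-{[(2R)-2-methylbutanoyl]oxy}germacra-1(10)Z,4Z,11(13)-trien-12,6-olide
Product: 34 (6R,7R,8S,9R)-9-acetoxy-8-hydroxy-14-{[(2R)-2-methylbutanoyl]oxy}germacra-1(10)Z,4Z,11(13)-trien-12,6-olide (CNP0005248.2)
Conditions: HF·pyridine, pyridine, THF, 0 °C to rt
Reagents that add atoms: none
Why: Fluoride-mediated desilylation under buffered acidic conditions should free the C8 hydroxyl without acetate migration from C9, opening of the lactone or addition to the α-methylene group.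

Compound list

1 | (4-bromobut-1-yn-1-yl)trimethylsilane | C[Si](C)(C)C#CCCBr | starting material
2 | propyne | CC#C | starting material
3 | [4-(trimethylsilyl)but-3-yn-1-yl]magnesium bromide | C[Si](C)(C)C#CCC[Mg]Br | intermediate
4 | [4-(trimethylsilyl)but-3-yn-1-yl]copper (MgBr2 complex) | C[Si](C)(C)C#CCC[Cu] | intermediate
5 | [(1Z)-2-methyl-6-(trimethylsilyl)hex-1-en-5-yn-1-yl]copper | [Cu]/C=C(/C)CCC#C[Si](C)(C)C | intermediate
6 | [(5Z)-6-iodo-5-methylhex-5-en-1-yn-1-yl]trimethylsilane | I/C=C(/C)CCC#C[Si](C)(C)C | intermediate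
7 | [(1Z)-2-methyl-6-(trimethylsilyl)hex-1-en-5-yn-1-yl]lithium | [Li]/C=C(/C)CCC#C[Si](C)(C)C | intermediate
8 | [(1Z)-2-methylhex-1-en-5-yne-1,6-diyl]bis(trimethylsilane) | C[Si](C)(C)/C=C(/C)CCC#C[Si](C)(C)C | intermediate
9 | lithium (5Z)-5-methyl-6-(trimethylsilyl)hex-5-en-1-yn-1-ide | [Li]C#CCC/C(C)=C\[Si](C)(C)C | intermediate
10 | (6Z)-6-methyl-7-(trimethylsilyl)hept-6-en-2-yn-1-ol | OCC#CCC/C(C)=C\[Si](C)(C)C | intermediate
11 | (2Z,6Z)-6-methyl-2-(tributylstannyl)-7-(trimethylsilyl)hepta-2,6-dien-1-ol | OC/C(=C/CC/C(C)=C\[Si](C)(C)C)[Sn](CCCC)(CCCC)CCCC | intermediate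
12 | (2Z,6Z)-2-iodo-6-methyl-7-(trimethylsilyl)hepta-2,6-dien-1-ol | OC/C(I)=C/CC/C(C)=C\[Si](C)(C)C | intermediate
13 | 2-[(4-methoxybenzyl)oxy]acetaldehyde | O=CCOCc1ccc(OC)cc1 | starting material
14 | methyl acrylate | C=CC(=O)OC | starting material
15 | methyl 3-hydroxy-4-[(4-methoxybenzyl)oxy]-2-methylidenebutanoate (racemic) | C=C(C(=O)OC)C(O)COCc1ccc(OC)cc1 | intermediate
16 | methyl (2Z)-2-(bromomethyl)-4-[(4-methoxybenzyl)oxy]but-2-enoate | COC(=O)/C(CBr)=C/COCc1ccc(OC)cc1 | intermediate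
17 | (4R)-2,2-dimethyl-1,3-dioxolane-4-carbaldehyde (R-glyceraldehyde acetonide) | O=C[C@H]1COC(C)(C)O1 | starting material
18 | allylindium dibromide derived from 16 | COC(=O)/C(C[In](Br)Br)=C/COCc1ccc(OC)cc1 | intermediate
19 | methyl (3S,4S)-4-[(4R)-2,2-dimethyl-1,3-dioxolan-4-yl]-4-hydroxy-3-{[(4-methoxybenzyl)oxy]methyl}-2-methylidenebutanoate | COC(=O)C(=C)[C@@H](COCc1ccc(OC)cc1)[C@H](O)[C@H]1COC(C)(C)O1 | intermediate
20 | methyl (3S,4S)-4-[(tert-butyldimethylsilyl)oxy]-4-[(4R)-2,2-dimethyl-1,3-dioxolan-4-yl]-3-{[(4-methoxybenzyl)oxy]methyl}-2-methylidenebutanoate | COC(=O)C(=C)[C@@H](COCc1ccc(OC)cc1)[C@H](O[Si](C)(C)C(C)(C)C)[C@H]1COC(C)(C)O1 | intermediate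
21 | methyl (3S,4S,5R)-4-[(tert-butyldimethylsilyl)oxy]-5,6-dihydroxy-3-{[(4-methoxybenzyl)oxy]methyl}-2-methylidenehexanoate | COC(=O)C(=C)[C@@H](COCc1ccc(OC)cc1)[C@H](O[Si](C)(C)C(C)(C)C)[C@H](O)CO | intermediate
22 | methyl (3S,4S)-4-[(tert-butyldimethylsilyl)oxy]-3-{[(4-methoxybenzyl)oxy]methyl}-2-methylidene-5-oxopentanoate | COC(=O)C(=C)[C@@H](COCc1ccc(OC)cc1)[C@H](O[Si](C)(C)C(C)(C)C)C=O | intermediate
23 | dichloro[(2Z,6Z)-1-hydroxy-6-methyl-7-(trimethylsilyl)hepta-2,6-dien-2-yl]chromium | OC/C(=C/CC/C(C)=C\[Si](C)(C)C)[Cr](Cl)Cl | intermediate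
24 | methyl (3S,4S,5R,6Z,10Z)-4-[(tert-butyldimethylsilyl)oxy]-5-hydroxy-6-(hydroxymethyl)-3-{[(4-methoxybenzyl)oxy]methyl}-10-methyl-2-methylidene-11-(trimethylsilyl)undeca-6,10-dienoate | C[Si](C)(C)/C=C(/C)CC/C=C(/CO)[C@@H](O)[C@@H](O[Si](C)(C)C(C)(C)C)[C@H](COCc1ccc(OC)cc1)C(=C)C(=O)OC | intermediate
25 | (2R)-2-methylbutanoic acid | CC[C@@H](C)C(=O)O | starting material
26 | methyl (3S,4S,5R,6Z,10Z)-4-[(tert-butyldimethylsilyl)oxy]-5-hydroxy-3-{[(4-methoxybenzyl)oxy]methyl}-10-methyl-6-({[(2R)-2-methylbutanoyl]oxy}methyl)-2-methylidene-11-(trimethylsilyl)undeca-6,10-dienoate | C[Si](C)(C)/C=C(/C)CC/C=C(/COC(=O)[C@H](C)CC)[C@@H](O)[C@@H](O[Si](C)(C)C(C)(C)C)[C@H](COCc1ccc(OC)cc1)C(=C)C(=O)OC | intermediate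
27 | methyl (3S,4S,5R,6Z,10Z)-5-acetoxy-4-[(tert-butyldimethylsilyl)oxy]-3-{[(4-methoxybenzyl)oxy]methyl}-10-methyl-6-({[(2R)-2-methylbutanoyl]oxy}methyl)-2-methylidene-11-(trimethylsilyl)undeca-6,10-dienoate | C[Si](C)(C)/C=C(/C)CC/C=C(/COC(=O)[C@H](C)CC)[C@@H](OC(C)=O)[C@@H](O[Si](C)(C)C(C)(C)C)[C@H](COCc1ccc(OC)cc1)C(=C)C(=O)OC | intermediate
28 | methyl (3S,4S,5R,6Z,10Z)-5-acetoxy-4-[(tert-butyldimethylsilyl)oxy]-11-iodo-3-{[(4-methoxybenzyl)oxy]methyl}-10-methyl-6-({[(2R)-2-methylbutanoyl]oxy}methyl)-2-methylideneundeca-6,10-dienoate | I/C=C(/C)CC/C=C(/COC(=O)[C@H](C)CC)[C@@H](OC(C)=O)[C@@H](O[Si](C)(C)C(C)(C)C)[C@H](COCc1ccc(OC)cc1)C(=C)C(=O)OC | intermediate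
29 | methyl (3S,4S,5R,6Z,10Z)-5-acetoxy-4-[(tert-butyldimethylsilyl)oxy]-3-(hydroxymethyl)-11-iodo-10-methyl-6-({[(2R)-2-methylbutanoyl]oxy}methyl)-2-methylideneundeca-6,10-dienoate | I/C=C(/C)CC/C=C(/COC(=O)[C@H](C)CC)[C@@H](OC(C)=O)[C@@H](O[Si](C)(C)C(C)(C)C)[C@H](CO)C(=C)C(=O)OC | intermediate
30 | methyl (3R,4S,5R,6Z,10Z)-5-acetoxy-4-[(tert-butyldimethylsilyl)oxy]-3-formyl-11-iodo-10-methyl-6-({[(2R)-2-methylbutanoyl]oxy}methyl)-2-methylideneundeca-6,10-dienoate (seco aldehyde; 7R,8S,9R in germacrane locants) | I/C=C(/C)CC/C=C(/COC(=O)[C@H](C)CC)[C@@H](OC(C)=O)[C@@H](O[Si](C)(C)C(C)(C)C)[C@H](C=O)C(=C)C(=O)OC | intermediate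
31 | C5 alkenylchromium dichloride of 30 (C–I replaced by C–CrCl2, Z geometry kept) | Cl[Cr](Cl)/C=C(/C)CC/C=C(/COC(=O)[C@H](C)CC)[C@@H](OC(C)=O)[C@@H](O[Si](C)(C)C(C)(C)C)[C@H](C=O)C(=C)C(=O)OC | intermediate
32 | ring-closed chromium alkoxide: ten-membered 1(10)Z,4Z-diene with C6–O–CrCl2 trans to the C7 methyl acrylate branch, 8-OTBS, 9-OAc, 14-O-(2R)-2-methylbutanoyl | Cl[Cr](Cl)O[C@@H]1/C=C(/C)CC/C=C(/COC(=O)[C@H](C)CC)[C@@H](OC(C)=O)[C@@H](O[Si](C)(C)C(C)(C)C)[C@H]1C(=C)C(=O)OC | intermediate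
33 | (6R,7S,8S,9R)-9-acetoxy-8-[(tert-butyldimethylsilyl)oxy]-14-{[(2R)-2-methylbutanoyl]oxy}germacra-1(10)Z,4Z,11(13)-trien-12,6-olide | C=C1C(=O)O[C@@H]2/C=C(/C)CC/C=C(/COC(=O)[C@H](C)CC)[C@@H](OC(C)=O)[C@@H](O[Si](C)(C)C(C)(C)C)[C@@H]12 | intermediate
34 | (6R,7R,8S,9R)-9-acetoxy-8-hydroxy-14-{[(2R)-2-methylbutanoyl]oxy}germacra-1(10)Z,4Z,11(13)-trien-12,6-olide (CNP0005248.2) | C=C1C(=O)O[C@@H]2/C=C(/C)CC/C=C(/COC(=O)[C@H](C)CC)[C@@H](OC(C)=O)[C@@H](O)[C@@H]12 | target

Total step count: 19.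
Longest linear sequence: 14 steps (steps 6–11, then steps 12–19); the other branch (steps 1–5, then 12–19) is 13 steps.

Steps most likely to fail

1. Step 18. What may go wrong: poor facial selectivity at C6 in the ring-forming addition, so that the carbinol with the C6 oxygen cis to the acrylate branch is formed. Fallback (C6 set by reduction of a ring ketone and not by the addition): it sets out from 30. The chromium-mediated closure is run as in step 18 but stopped cold and worked up before acylation, so that the ring-closed carbinols are kept as hydroxy esters. The unwanted epimer, the ring-closed (6S)-hydroxy ester F1, is oxidised with Dess–Martin periodinane to the macrocyclic C6 enone F2. Luche reduction (NaBH4, CeCl3·7H2O, MeOH, −78 °C) from the outer face of the ring should then give the ring-closed (6R)-hydroxy ester F3. F3 lactonises with PPTS in CH2Cl2, and the route is rejoined at 33.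

2. Step 12. What may go wrong: poor facial selectivity in the addition to the α-silyloxy aldehyde, so that much of the material has the wrong configuration at C9. Fallback (inversion by substitution instead of control in the addition): it sets out from 12 and 22. The coupling is run as in step 12, and the unwanted product, the C9-epimeric diol F4, is esterified at C14 as in step 13 to the C9-epimeric C14 ester F5. Mitsunobu reaction of F5 with acetic acid (PPh3, DIAD, THF, 0 °C) should install the C9 acetate with inversion, and the route is rejoined at 27.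

3. Step 8. What may go wrong: loss of the syn relation between C7 and C8, or attack on the wrong face of the aldehyde, in the aqueous indium reaction. Fallback (closed boron transition state instead of a metal Barbier reaction): it sets out from 15. Acetylation (Ac2O, DMAP, CH2Cl2) gives the Morita–Baylis–Hillman acetate F6. Copper-catalysed borylation with allylic transposition (B2pin2, CuCl, KOAc, DMF, rt) gives the allylboronate F7, in which the borylmethyl group is cis to the CH2OPMB branch. Thermal allylboration of 17 (toluene, 60 °C) through a chair transition state should give the syn, Felkin–Anh adduct, and the route is rejoined at 19.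

Further compounds
F1 | step 18 | ring-closed (6S)-hydroxy ester, C6 epimer of the carbinol of 32, as methyl ester | C=C(C(=O)OC)[C@H]1[C@@H](O)/C=C(/C)CC/C=C(/COC(=O)[C@H](C)CC)[C@@H](OC(C)=O)[C@H]1O[Si](C)(C)C(C)(C)C
F2 | step 18 | macrocyclic C6 enone (ten-membered 1(10)Z,4Z-dienone with C7 methyl acrylate branch, 8-OTBS, 9-OAc, C14 ester) | C=C(C(=O)OC)[C@H]1C(=O)/C=C(/C)CC/C=C(/COC(=O)[C@H](C)CC)[C@@H](OC(C)=O)[C@H]1O[Si](C)(C)C(C)(C)C
F3 | step 18 | ring-closed (6R)-hydroxy ester (free alcohol of 32) | C=C(C(=O)OC)[C@H]1[C@H](O)/C=C(/C)CC/C=C(/COC(=O)[C@H](C)CC)[C@@H](OC(C)=O)[C@H]1O[Si](C)(C)C(C)(C)C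
F4 | step 12 | methyl (3S,4S,5S,6Z,10Z)-4-[(tert-butyldimethylsilyl)oxy]-5-hydroxy-6-(hydroxymethyl)-3-{[(4-methoxybenzyl)oxy]methyl}-10-methyl-2-methylidene-11-(trimethylsilyl)undeca-6,10-dienoate (C9 epimer of 24) | C[Si](C)(C)/C=C(/C)CC/C=C(/CO)[C@H](O)[C@@H](O[Si](C)(C)C(C)(C)C)[C@H](COCc1ccc(OC)cc1)C(=C)C(=O)OC
F5 | step 12 | methyl (3S,4S,5S,6Z,10Z)-4-[(tert-butyldimethylsilyl)oxy]-5-hydroxy-3-{[(4-methoxybenzyl)oxy]methyl}-10-methyl-6-({[(2R)-2-methylbutanoyl]oxy}methyl)-2-methylidene-11-(trimethylsilyl)undeca-6,10-dienoate (C9 epimer of 26) | C[Si](C)(C)/C=C(/C)CC/C=C(/COC(=O)[C@H](C)CC)[C@H](O)[C@@H](O[Si](C)(C)C(C)(C)C)[C@H](COCc1ccc(OC)cc1)C(=C)C(=O)OC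
F6 | step 8 | methyl 3-acetoxy-4-[(4-methoxybenzyl)oxy]-2-methylidenebutanoate (racemic) | C=C(C(=O)OC)C(OC(C)=O)COCc1ccc(OC)cc1
F7 | step 8 | methyl (2E)-4-[(4-methoxybenzyl)oxy]-2-[(4,4,5,5-tetramethyl-1,3,2-dioxaborolan-2-yl)methyl]but-2-enoate | COC(=O)/C(CB1OC(C)(C)C(C)(C)O1)=C/COCc1ccc(OC)cc1
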